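**Retrosynthetic overview**

1. The last C–C bond joins the β-carbon of the ring-C enone (C-5 of the hydroazulenone) to the ethylene linker by a Stork–Danheiser union, which splits the target into an AB-ring (oxepane–cyclohexane) alkyllithium and the CD-ring (cycloheptenone–cyclopentane) vinylogous ester 19.
2. In the CD half, ring C is closed by an intramolecular Claisen condensation (keto ester 15 to 1,3-dione 16). Before that, both bonds that tie ring C to ring D (ring-fusion CH–CMe2 and ring-fusion CH–CH2 next to the carbonyl) are made in one tandem double Ireland–Claisen rearrangement of the cyclopentenediol diester 8.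
3. Enabling feature: in ring D the two ring-fusion CH carbons are vicinal and cis, each bears an exocyclic carbon that is α to a carbonyl-level carbon of ring C, and the tertiary carbinol beside them can be read as a hydrated ring alkene. This is a twofold γ,δ-unsaturated carbonyl retron on one cyclopentene, so one reagent-set cis-diol relays its configuration to both ring-fusion centres, and the carbinol is regenerated afterwards by face-selective hydration.
4. In the AB half, rings A and B are formed together by a silyl-triflate-initiated bis-epoxide cascade of an all-(R) diepoxide that ends on a silyloxydiene; the axial tertiary alcohol comes from equatorial methyl addition to the ring-B ketone.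
5. Order of ring formation: D (bought), then C (step 9, on the bonds made in step 6); A and B together (step 17); the halves are joined last (step 22).

Key step: step 6

Remark: 20 is taken as the pure (2E) isomer; the stereolabile carbon between the carbonyls of 16 and the carbinol carbon of the in-flask adduct 34 are written without configuration because both are erased later.

**CD-ring half**

Step 1
Reactants: 1 2-methylcyclopent-2-en-1-one
Product: 2 (1S)-2-methylcyclopent-2-en-1-ol
Conditions: (R)-2-methyl-CBS-oxazaborolidine (0.1 equiv), BH3·SMe2, THF, −20 °C; then MeOH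
Reagents that add atoms: none
Why: CBS reduction of an α-substituted cyclic enone, in which the substituted alkenyl side acts as the large group, should deliver hydride 1,2 to one carbonyl face under catalyst control and give the (S)-allylic alcohol.

Step 2
Reactants: 2 (1S)-2-methylcyclopent-2-en-1-ol
Product: 3 (1S,2S,5R)-1-methyl-6-oxabicyclo[3.1.0]hexan-2-ol
Conditions: VO(acac)2 (2 mol%), t-BuOOH, CH2Cl2, 0 → 23 °C
Reagents that add atoms: tert-butyl hydroperoxide, CC(C)(C)OO
Why: Hydroxyl-directed vanadium-catalysed epoxidation should deliver oxygen to the alkene face syn to the allylic hydroxyl, which sets the cis relation of the two oxygens.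

Step 3
Reactants: 3 (1S,2S,5R)-1-methyl-6-oxabicyclo[3.1.0]hexan-2-ol
Product: 6 (1R,5S)-1-methylcyclopent-2-ene-1,5-diol, via hydroxy selenide 4 (not isolated), via selenoxide 5 (not isolated)
Conditions: (PhSe)2, NaBH4, EtOH, 23 → 60 °C; then 30% H2O2, pyridine, THF, 0 → 40 °C
Reagents that add atoms: none
Why: SN2 opening of the epoxide by selenolate at the less substituted carbon, followed by selenoxide syn-elimination away from the carbinol carbon, should transpose the epoxide into the tertiary allylic alcohol without touching either C–O stereocentre.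

Step 4
Reactants: 6 (1R,5S)-1-methylcyclopent-2-ene-1,5-diol
Product: 7 (1S,2R)-2-hydroxy-2-methylcyclopent-3-en-1-yl acetate
Conditions: Ac2O (1.05 equiv), pyridine, CH2Cl2, 0 °C
Reagents that add atoms: acetic anhydride, CC(=O)OC(C)=O
Why: Acylation should select the secondary hydroxyl over the tertiary one on steric grounds.

Step 5
Reactants: 7 (1S,2R)-2-hydroxy-2-methylcyclopent-3-en-1-yl acetate
Product: 8 (1R,5S)-5-(acetyloxy)-1-methylcyclopent-2-en-1-yl 2-methylpropanoate
Conditions: (i-PrCO)2O, DMAP (1.2 equiv), Et3N, CH2Cl2, 35 °C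
Reagents that add atoms: isobutyric anhydride, CC(C)C(=O)OC(=O)C(C)C
Why: DMAP-mediated acylation of the remaining tertiary allylic alcohol runs under non-ionising basic conditions, so the C–O stereocentre should stay intact.

Step 6
Reactants: 8 (1R,5S)-5-(acetyloxy)-1-methylcyclopent-2-en-1-yl 2-methylpropanoate
Product: 12 2-[(1R,5R)-5-(carboxymethyl)-4-methylcyclopent-3-en-1-yl]-2-methylpropanoic acid, via bis(silyl ketene acetal) 9 (not isolated), via mono-rearranged silyl ester 10 (not isolated), via bis(silyl ester) 11 (not isolated)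
Conditions: LiN(i-Pr)2 (2.6 equiv), TBSCl (3 equiv), DMPU, THF, −78 → 23 °C; then PhMe, 90 °C; then 1 M HCl, THF
Reagents that add atoms: none
Why: Double deprotonation and O-silylation give the bis(ketene acetal) 9, in which only the isobutyrate-derived unit sits on an allylic oxygen; its [3,3] shift forms the bond from the CMe2 carbon to the far alkene carbon and moves the alkene next to the second oxygen, which makes the acetate-derived ketene acetal allylic so that a second [3,3] shift forms the CH2–ring bond on the neighbouring carbon and leaves a ring alkene for later hydration. The closest known reaction type is the Ireland–Claisen rearrangement of cyclic allylic esters, established for isobutyrates (quaternary carbon) and for acetates; here two such shifts run in sequence in one flask. No ring is closed in this step: each bond forms through a six-membered pericyclic transition state on the cyclopentene, and the two acid arms are the handles for the later Claisen closure of ring C. Both new stereocentres are set by suprafacial 1,3-transfer, each carbon arriving on the ring face that the departing oxygen occupied, so the cis-diol configuration made in steps 1 to 3 becomes the cis ring fusion in one absolute configuration. The step needs the right order of the shifts and delivery of the second carbon cis to the bulky first one: the order is secured because only the tertiary ester is allylic at the start, the cis delivery because an antarafacial shift is impossible on a five-membered ring, and ketene acetal geometry is irrelevant because each enolised carbon carries two identical substituents.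

Step 7
Reactants: 12 2-[(1R,5R)-5-(carboxymethyl)-4-methylcyclopent-3-en-1-yl]-2-methylpropanoic acid
Product: 13 2-[(1R,5R)-5-(2-methoxy-2-oxoethyl)-4-methylcyclopent-3-en-1-yl]-2-methylpropanoic acid
Conditions: MeOH (1.2 equiv), EDC·HCl (1.05 equiv), DMAP (0.1 equiv), CH2Cl2, 0 °C
Reagents that add atoms: methanol, CO
Why: Steglich esterification should select the unhindered acetic acid arm, because the α,α-dimethyl acid is activated and attacked far more slowly.

Step 8
Reactants: 13 2-[(1R,5R)-5-(2-methoxy-2-oxoethyl)-4-methylcyclopent-3-en-1-yl]-2-methylpropanoic acid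
Product: 15 methyl 2-[(1R,5R)-2-methyl-5-(2-methyl-3-oxopentan-2-yl)cyclopent-2-en-1-yl]acetate, via acid chloride 14 (not isolated)
Conditions: (COCl)2, DMF (cat.), CH2Cl2, 0 → 23 °C; then EtMgBr, Fe(acac)3 (3 mol%), THF, −78 °C
Reagents that add atoms: ethylmagnesium bromide, CC[Mg]Br
Why: Iron-catalysed acylation of a Grignard reagent by an acid chloride stops at the ketone and should be much faster than attack on the methyl ester, and the α,α-dimethyl acid chloride cannot form a ketene.

Step 9
Reactants: 15 methyl 2-[(1R,5R)-2-methyl-5-(2-methyl-3-oxopentan-2-yl)cyclopent-2-en-1-yl]acetate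
Product: 16 (3aR,8aR)-1,4,4,6-tetramethyl-3,3a,4,6,8,8a-hexahydroazulene-5,7-dione
Conditions: KOt-Bu (2.5 equiv), THF, 0 → 45 °C; then 1 M HCl
Reagents that add atoms: none
Why: In this intramolecular Claisen condensation the ketone can enolise only at its ethyl CH2, and that enolate should acylate at the unhindered ester to close ring C (7-exo-trig), driven by deprotonation of the 2-methyl-1,3-dione, while the cis ring fusion is safe because neither ring-fusion carbon is α to a carbonyl.

Step 10
Reactants: 16 (3aR,8aR)-1,4,4,6-tetramethyl-3,3a,4,6,8,8a-hexahydroazulene-5,7-dione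
Product: 17 (3aR,8aR)-7-methoxy-1,4,4,6-tetramethyl-3a,4,8,8a-tetrahydroazulen-5(3H)-one
Conditions: HC(OMe)3, MeOH, p-TsOH·H2O (5 mol%), 23 °C
Reagents that add atoms: trimethyl orthoformate, COC(OC)OC
Why: Acid-catalysed enol ether formation under equilibrating conditions should place the methoxy group on the carbonyl flanked by CH2 and leave the ketone beside the gem-dimethyl carbon, which is the less congested vinylogous ester.

Step 11
Reactants: 17 (3aR,8aR)-7-methoxy-1,4,4,6-tetramethyl-3a,4,8,8a-tetrahydroazulen-5(3H)-one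
Product: 18 (1R,3aR,8aR)-1-hydroxy-7-methoxy-1,4,4,6-tetramethyl-2,3,3a,4,8,8a-hexahydroazulen-5(1H)-one
Conditions: Mn(dpm)3 (10 mol%), PhSiH3, O2 (1 atm), i-PrOH, 0 → 23 °C
Reagents that add atoms: dioxygen, O=O
Why: In this Mukaiyama hydration, hydrogen-atom transfer to the trisubstituted ring-D alkene gives the tertiary radical, which O2 should trap on the convex face of the cis-fused bicycle (anti to the ring-C methylene on the next carbon), so that the hydroxyl ends cis to the ring-fusion hydrogens, while the tetrasubstituted push–pull alkene of ring C should not react.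

Step 12
Reactants: 18 (1R,3aR,8aR)-1-hydroxy-7-methoxy-1,4,4,6-tetramethyl-2,3,3a,4,8,8a-hexahydroazulen-5(1H)-one
Product: 19 (1R,3aR,8aR)-7-methoxy-1,4,4,6-tetramethyl-1-[(triethylsilyl)oxy]-2,3,3a,4,8,8a-hexahydroazulen-5(1H)-one
Conditions: TESOTf, 2,6-lutidine, CH2Cl2, −40 → 0 °C
Reagents that add atoms: triethylsilyl trifluoromethanesulfonate, CC[Si](CC)(CC)OS(=O)(=O)C(F)(F)F
Why: Silylation with a silyl triflate and a hindered pyridine base is the standard way to cap a tertiary alcohol and removes the acidic proton before the organolithium step.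

**AB-ring half**

Step 13
Reactants: 20 geranyl bromide; 21 N-methoxy-N-methylacetamide
Product: 23 (4E)-N-methoxy-N,5,9-trimethyldeca-4,8-dienamide, via lithium enolate 22 (not isolated)
Conditions: LiN(i-Pr)2, THF, −78 °C; then 20, −78 → 0 °C
Reagents that add atoms: none
Why: SN2 alkylation of the amide enolate at the primary allylic bromide should extend the chain by two carbons and keep the E alkene.

Step 14
Reactants: 23 (4E)-N-methoxy-N,5,9-trimethyldeca-4,8-dienamide
Product: 24 3-[(2R,3R)-3-{2-[(2R)-3,3-dimethyloxiran-2-yl]ethyl}-3-methyloxiran-2-yl]-N-methoxy-N-methylpropanamide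
Conditions: D-fructose-derived diacetonide ketone catalyst (0.6 equiv), KHSO5 (as Oxone), K2CO3, Bu4NHSO4, MeCN/CH2(OMe)2/aq. Na2B4O7 buffer, 0 °C
Reagents that add atoms: potassium peroxymonosulfate (Oxone), [K+].[O-]OS(O)(=O)=O
Why: In this Shi epoxidation the chiral dioxirane should epoxidise both trisubstituted alkenes through the same spiro transition state to give the all-(R) bis-epoxide under catalyst control, and the amide is inert.

Step 15
Reactants: 24 3-[(2R,3R)-3-{2-[(2R)-3,3-dimethyloxiran-2-yl]ethyl}-3-methyloxiran-2-yl]-N-methoxy-N-methylpropanamide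
Product: 25 1-[(2R,3R)-3-{2-[(2R)-3,3-dimethyloxiran-2-yl]ethyl}-3-methyloxiran-2-yl]hex-5-en-3-one
Conditions: allylMgBr, THF, −78 °C; then aq. NH4Cl
Reagents that add atoms: allylmagnesium bromide, C=CC[Mg]Br
Why: In this Weinreb ketone synthesis the chelated tetrahedral intermediate prevents over-addition, and the trisubstituted epoxides should survive the Grignard reagent at low temperature.

Step 16
Reactants: 25 1-[(2R,3R)-3-{2-[(2R)-3,3-dimethyloxiran-2-yl]ethyl}-3-methyloxiran-2-yl]hex-5-en-3-one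
Product: 26 tert-butyl({(3Z)-1-[(2R,3R)-3-{2-[(2R)-3,3-dimethyloxiran-2-yl]ethyl}-3-methyloxiran-2-yl]hexa-3,5-dien-3-yl}oxy)dimethylsilane
Conditions: KN(SiMe3)2, TBSCl, THF, −78 °C
Reagents that add atoms: tert-butyldimethylsilyl chloride, CC(C)(C)[Si](C)(C)Cl
Why: Deprotonation should occur at the doubly activated CH2 between the carbonyl and the vinyl group, and O-silylation of that dienolate gives the 2-silyloxy diene regioselectively, expected as the Z isomer.

Step 17
Reactants: 26 tert-butyl({(3Z)-1-[(2R,3R)-3-{2-[(2R)-3,3-dimethyloxiran-2-yl]ethyl}-3-methyloxiran-2-yl]hexa-3,5-dien-3-yl}oxy)dimethylsilane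
Product: 27 (3R,5aR,6R,9aR)-3-[(tert-butyldimethylsilyl)oxy]-6-ethenyl-2,2,5a-trimethyloctahydro-1-benzoxepin-7(2H)-one
Conditions: TBSOTf (0.3 equiv), 2,6-di-tert-butyl-4-methylpyridine (0.5 equiv), CH2Cl2, −78 °C
Reagents that add atoms: none
Why: In this epoxide-opening cascade (tandem oxa- and carbacyclisation) silylation of the terminal epoxide should trigger attack of the internal epoxide oxygen on its tertiary carbon, and the resulting epoxonium is opened at its tertiary carbon with inversion by the α-carbon of the silyloxydiene through a chair transition state, so that ring A (oxepane) and ring B (cyclohexanone) form trans-fused with the stereocentres fixed in step 14 and the vinyl group equatorial, while the silyl group leaving the enol oxygen carries the chain.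

Step 18
Reactants: 27 (3R,5aR,6R,9aR)-3-[(tert-butyldimethylsilyl)oxy]-6-ethenyl-2,2,5a-trimethyloctahydro-1-benzoxepin-7(2H)-one
Product: 28 (3R,5aR,6R,7S,9aR)-3-[(tert-butyldimethylsilyl)oxy]-6-ethenyl-2,2,5a,7-tetramethyldecahydro-1-benzoxepin-7-ol
Conditions: MeLi, CeCl3, THF, −78 °C; then aq. NH4Cl
Reagents that add atoms: methyllithium, [Li]C
Why: The organocerium 1,2-addition should come from the equatorial direction because the axial path is blocked by the 1,3-diaxial angular methyl, giving the axial tertiary alcohol, and the non-basic reagent avoids enolisation of the β,γ-unsaturated ketone.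

Step 19
Reactants: 28 (3R,5aR,6R,7S,9aR)-3-[(tert-butyldimethylsilyl)oxy]-6-ethenyl-2,2,5a,7-tetramethyldecahydro-1-benzoxepin-7-ol
Product: 29 tert-butyl{[(3R,5aR,6R,7S,9aR)-6-ethenyl-2,2,5a,7-tetramethyl-7-[(triethylsilyl)oxy]decahydro-1-benzoxepin-3-yl]oxy}dimethylsilane
Conditions: TESOTf, 2,6-lutidine, CH2Cl2, 0 → 23 °C
Reagents that add atoms: triethylsilyl trifluoromethanesulfonate, CC[Si](CC)(CC)OS(=O)(=O)C(F)(F)F
Why: Silyl triflate silylation caps the hindered tertiary alcohol, which would otherwise close a tetrahydrofuran onto the later primary iodide and quench the organolithium.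

Step 20
Reactants: 29 tert-butyl{[(3R,5aR,6R,7S,9aR)-6-ethenyl-2,2,5a,7-tetramethyl-7-[(triethylsilyl)oxy]decahydro-1-benzoxepin-3-yl]oxy}dimethylsilane
Product: 31 2-[(3R,5aR,6R,7S,9aR)-3-[(tert-butyldimethylsilyl)oxy]-2,2,5a,7-tetramethyl-7-[(triethylsilyl)oxy]decahydro-1-benzoxepin-6-yl]ethan-1-ol, via alkylborane 30 (not isolated)
Conditions: 9-BBN, THF, 23 °C; then NaOH, H2O2, 0 °C
Reagents that add atoms: hydrogen peroxide, OO
Why: Hydroboration–oxidation of the monosubstituted alkene with the bulky borane should place boron, and then oxygen, on the terminal carbon only.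

Step 21
Reactants: 31 2-[(3R,5aR,6R,7S,9aR)-3-[(tert-butyldimethylsilyl)oxy]-2,2,5a,7-tetramethyl-7-[(triethylsilyl)oxy]decahydro-1-benzoxepin-6-yl]ethan-1-ol
Product: 32 tert-butyl{[(3R,5aR,6R,7S,9aR)-6-(2-iodoethyl)-2,2,5a,7-tetramethyl-7-[(triethylsilyl)oxy]decahydro-1-benzoxepin-3-yl]oxy}dimethylsilane
Conditions: I2, PPh3, imidazole, CH2Cl2, 0 °C
Reagents that add atoms: iodine, II
Why: The Appel reaction converts the primary alcohol into the iodide by SN2 at a carbon that is not stereogenic.

**Union and end game**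

Step 22
Reactants: 32 tert-butyl{[(3R,5aR,6R,7S,9aR)-6-(2-iodoethyl)-2,2,5a,7-tetramethyl-7-[(triethylsilyl)oxy]decahydro-1-benzoxepin-3-yl]oxy}dimethylsilane; 19 (1R,3aR,8aR)-7-methoxy-1,4,4,6-tetramethyl-1-[(triethylsilyl)oxy]-2,3,3a,4,8,8a-hexahydroazulen-5(1H)-one
Product: 35 (1R,3aR,8aR)-5-{2-[(3R,5aR,6R,7S,9aR)-3-[(tert-butyldimethylsilyl)oxy]-2,2,5a,7-tetramethyl-7-[(triethylsilyl)oxy]decahydro-1-benzoxepin-6-yl]ethyl}-1,4,4,6-tetramethyl-1-[(triethylsilyl)oxy]-2,3,3a,4,8,8a-hexahydroazulen-7(1H)-one, via alkyllithium 33 (not isolated), via carbinol adduct 34 (not isolated)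
Conditions: t-BuLi (2.1 equiv), Et2O, −78 °C; then 19, THF, −78 → −20 °C; then 1 M HCl, THF, 0 °C
Reagents that add atoms: water, O
Why: In this Stork–Danheiser sequence, iodine–lithium exchange gives the primary alkyllithium, which should add 1,2 to the vinylogous ester carbonyl (no α-hydrogen on its quaternary side), and acid then ionises the tertiary allylic alcohol and hydrolyses the enol ether to the transposed β-alkyl enone without creating a stereocentre.

Step 23
Reactants: 35 (1R,3aR,8aR)-5-{2-[(3R,5aR,6R,7S,9aR)-3-[(tert-butyldimethylsilyl)oxy]-2,2,5a,7-tetramethyl-7-[(triethylsilyl)oxy]decahydro-1-benzoxepin-6-yl]ethyl}-1,4,4,6-tetramethyl-1-[(triethylsilyl)oxy]-2,3,3a,4,8,8a-hexahydroazulen-7(1H)-one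
Product: 36 (1R,3aR,8aR)-5-{2-[(3R,5aR,6R,7S,9aR)-3,7-dihydroxy-2,2,5a,7-tetramethyldecahydro-1-benzoxepin-6-yl]ethyl}-1-hydroxy-1,4,4,6-tetramethyl-2,3,3a,4,8,8a-hexahydroazulen-7(1H)-one (CNP0397160.1)
Conditions: HF·pyridine, pyridine, THF, 0 → 23 °C
Reagents that add atoms: none
Why: Fluoride-mediated cleavage should remove the secondary tert-butyldimethylsilyl ether and both tertiary triethylsilyl ethers under buffered conditions that leave the enone and the tertiary alcohols untouched.

**Compound list**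

1 | 2-methylcyclopent-2-en-1-one | CC1=CCCC1=O | starting material
2 | (1S)-2-methylcyclopent-2-en-1-ol | CC1=CCC[C@@H]1O | intermediate
3 | (1S,2S,5R)-1-methyl-6-oxabicyclo[3.1.0]hexan-2-ol (epoxide cis to the hydroxyl) | C[C@@]12O[C@@H]1CC[C@@H]2O | intermediate
4 | (1S,2S,3S)-2-methyl-3-(phenylselanyl)cyclopentane-1,2-diol | C[C@@]1(O)[C@@H]([Se]c2ccccc2)CC[C@@H]1O | intermediate (formed in the flask, not isolated)
5 | (1S,2S,3S)-3-(benzeneseleninyl)-2-methylcyclopentane-1,2-diol | C[C@@]1(O)[C@@H]([Se](=O)c2ccccc2)CC[C@@H]1O | intermediate (formed in the flask, not isolated)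
6 | (1R,5S)-1-methylcyclopent-2-ene-1,5-diol (cis-diol) | C[C@@]1(O)C=CC[C@@H]1O | intermediate
7 | (1S,2R)-2-hydroxy-2-methylcyclopent-3-en-1-yl acetate | C[C@@]1(O)C=CC[C@@H]1OC(C)=O | intermediate
8 | (1R,5S)-5-(acetyloxy)-1-methylcyclopent-2-en-1-yl 2-methylpropanoate | C[C@@]1(OC(=O)C(C)C)C=CC[C@@H]1OC(C)=O | intermediate
9 | bis(tert-butyldimethylsilyl ketene acetal) of 8 | C[C@@]1(OC(O[Si](C)(C)C(C)(C)C)=C(C)C)C=CC[C@@H]1OC(=C)O[Si](C)(C)C(C)(C)C | intermediate (formed in the flask, not isolated)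
10 | tert-butyldimethylsilyl 2-[(1R,4S)-4-({1-[(tert-butyldimethylsilyl)oxy]ethenyl}oxy)-3-methylcyclopent-2-en-1-yl]-2-methylpropanoate | CC1=C[C@H](C(C)(C)C(=O)O[Si](C)(C)C(C)(C)C)C[C@@H]1OC(=C)O[Si](C)(C)C(C)(C)C | intermediate (formed in the flask, not isolated)
11 | bis(tert-butyldimethylsilyl) ester of diacid 12 | CC1=CC[C@@H](C(C)(C)C(=O)O[Si](C)(C)C(C)(C)C)[C@H]1CC(=O)O[Si](C)(C)C(C)(C)C | intermediate (formed in the flask, not isolated)
12 | 2-[(1R,5R)-5-(carboxymethyl)-4-methylcyclopent-3-en-1-yl]-2-methylpropanoic acid | CC1=CC[C@@H](C(C)(C)C(O)=O)[C@H]1CC(O)=O | intermediate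
13 | 2-[(1R,5R)-5-(2-methoxy-2-oxoethyl)-4-methylcyclopent-3-en-1-yl]-2-methylpropanoic acid | CC1=CC[C@@H](C(C)(C)C(O)=O)[C@H]1CC(=O)OC | intermediate
14 | methyl 2-[(1R,5R)-5-(1-chloro-2-methyl-1-oxopropan-2-yl)-2-methylcyclopent-2-en-1-yl]acetate | CC1=CC[C@@H](C(C)(C)C(Cl)=O)[C@H]1CC(=O)OC | intermediate (formed in the flask, not isolated)
15 | methyl 2-[(1R,5R)-2-methyl-5-(2-methyl-3-oxopentan-2-yl)cyclopent-2-en-1-yl]acetate | CC1=CC[C@@H](C(C)(C)C(=O)CC)[C@H]1CC(=O)OC | intermediate
16 | (3aR,8aR)-1,4,4,6-tetramethyl-3,3a,4,6,8,8a-hexahydroazulene-5,7-dione (cis-fused; C-6 stereolabile) | CC1=CC[C@@H]2[C@H]1CC(=O)C(C)C(=O)C2(C)C | intermediate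
17 | (3aR,8aR)-7-methoxy-1,4,4,6-tetramethyl-3a,4,8,8a-tetrahydroazulen-5(3H)-one | CC1=CC[C@@H]2[C@H]1CC(OC)=C(C)C(=O)C2(C)C | intermediate
18 | (1R,3aR,8aR)-1-hydroxy-7-methoxy-1,4,4,6-tetramethyl-2,3,3a,4,8,8a-hexahydroazulen-5(1H)-one | C[C@@]1(O)CC[C@@H]2[C@H]1CC(OC)=C(C)C(=O)C2(C)C | intermediate
19 | (1R,3aR,8aR)-7-methoxy-1,4,4,6-tetramethyl-1-[(triethylsilyl)oxy]-2,3,3a,4,8,8a-hexahydroazulen-5(1H)-one | C[C@@]1(O[Si](CC)(CC)CC)CC[C@@H]2[C@H]1CC(OC)=C(C)C(=O)C2(C)C | intermediate
20 | geranyl bromide, (2E)-1-bromo-3,7-dimethylocta-2,6-diene | CC(C)=CCC/C(C)=C/CBr | starting material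
21 | N-methoxy-N-methylacetamide | CON(C)C(C)=O | starting material
22 | lithium enolate of 21 | [Li]OC(=C)N(C)OC | intermediate (formed in the flask, not isolated)
23 | (4E)-N-methoxy-N,5,9-trimethyldeca-4,8-dienamide | CON(C)C(=O)CC/C=C(\C)CCC=C(C)C | intermediate
24 | 3-[(2R,3R)-3-{2-[(2R)-3,3-dimethyloxiran-2-yl]ethyl}-3-methyloxiran-2-yl]-N-methoxy-N-methylpropanamide | CON(C)C(=O)CC[C@H]1O[C@]1(C)CC[C@H]1OC1(C)C | intermediate
25 | 1-[(2R,3R)-3-{2-[(2R)-3,3-dimethyloxiran-2-yl]ethyl}-3-methyloxiran-2-yl]hex-5-en-3-one | C=CCC(=O)CC[C@H]1O[C@]1(C)CC[C@H]1OC1(C)C | intermediate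
26 | tert-butyl({(3Z)-1-[(2R,3R)-3-{2-[(2R)-3,3-dimethyloxiran-2-yl]ethyl}-3-methyloxiran-2-yl]hexa-3,5-dien-3-yl}oxy)dimethylsilane | C=C/C=C(O[Si](C)(C)C(C)(C)C)/CC[C@H]1O[C@]1(C)CC[C@H]1OC1(C)C | intermediate
27 | (3R,5aR,6R,9aR)-3-[(tert-butyldimethylsilyl)oxy]-6-ethenyl-2,2,5a-trimethyloctahydro-1-benzoxepin-7(2H)-one | C=C[C@@H]1[C@@]2(C)CC[C@@H](O[Si](C)(C)C(C)(C)C)C(C)(C)O[C@@H]2CCC1=O | intermediate
28 | (3R,5aR,6R,7S,9aR)-3-[(tert-butyldimethylsilyl)oxy]-6-ethenyl-2,2,5a,7-tetramethyldecahydro-1-benzoxepin-7-ol | C=C[C@@H]1[C@@]2(C)CC[C@@H](O[Si](C)(C)C(C)(C)C)C(C)(C)O[C@@H]2CC[C@]1(C)O | intermediate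
29 | tert-butyl{[(3R,5aR,6R,7S,9aR)-6-ethenyl-2,2,5a,7-tetramethyl-7-[(triethylsilyl)oxy]decahydro-1-benzoxepin-3-yl]oxy}dimethylsilane | C=C[C@@H]1[C@@]2(C)CC[C@@H](O[Si](C)(C)C(C)(C)C)C(C)(C)O[C@@H]2CC[C@]1(C)O[Si](CC)(CC)CC | intermediate
30 | B-alkyl-9-borabicyclo[3.3.1]nonane from 29 (boron on the terminal carbon) | B1(CC[C@@H]3[C@@]4(C)CC[C@@H](O[Si](C)(C)C(C)(C)C)C(C)(C)O[C@@H]4CC[C@]3(C)O[Si](CC)(CC)CC)C2CCCC1CCC2 | intermediate (formed in the flask, not isolated)
31 | 2-[(3R,5aR,6R,7S,9aR)-3-[(tert-butyldimethylsilyl)oxy]-2,2,5a,7-tetramethyl-7-[(triethylsilyl)oxy]decahydro-1-benzoxepin-6-yl]ethan-1-ol | OCC[C@@H]1[C@@]2(C)CC[C@@H](O[Si](C)(C)C(C)(C)C)C(C)(C)O[C@@H]2CC[C@]1(C)O[Si](CC)(CC)CC | intermediate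
32 | tert-butyl{[(3R,5aR,6R,7S,9aR)-6-(2-iodoethyl)-2,2,5a,7-tetramethyl-7-[(triethylsilyl)oxy]decahydro-1-benzoxepin-3-yl]oxy}dimethylsilane | ICC[C@@H]1[C@@]2(C)CC[C@@H](O[Si](C)(C)C(C)(C)C)C(C)(C)O[C@@H]2CC[C@]1(C)O[Si](CC)(CC)CC | intermediate
33 | primary alkyllithium from 32 | [Li]CC[C@@H]1[C@@]2(C)CC[C@@H](O[Si](C)(C)C(C)(C)C)C(C)(C)O[C@@H]2CC[C@]1(C)O[Si](CC)(CC)CC | intermediate (formed in the flask, not isolated)
34 | tertiary carbinol from 1,2-addition of 33 to 19 (carbinol configuration undefined) | C[C@@]1(O[Si](CC)(CC)CC)CC[C@@H]2[C@H]1CC(OC)=C(C)C(O)(CC[C@@H]1[C@@]3(C)CC[C@@H](O[Si](C)(C)C(C)(C)C)C(C)(C)O[C@@H]3CC[C@]1(C)O[Si](CC)(CC)CC)C2(C)C | intermediate (formed in the flask, not isolated)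
35 | (1R,3aR,8aR)-5-{2-[(3R,5aR,6R,7S,9aR)-3-[(tert-butyldimethylsilyl)oxy]-2,2,5a,7-tetramethyl-7-[(triethylsilyl)oxy]decahydro-1-benzoxepin-6-yl]ethyl}-1,4,4,6-tetramethyl-1-[(triethylsilyl)oxy]-2,3,3a,4,8,8a-hexahydroazulen-7(1H)-one | C[C@@]1(O[Si](CC)(CC)CC)CC[C@@H]2[C@H]1CC(=O)C(C)=C(CC[C@@H]1[C@@]3(C)CC[C@@H](O[Si](C)(C)C(C)(C)C)C(C)(C)O[C@@H]3CC[C@]1(C)O[Si](CC)(CC)CC)C2(C)C | intermediate
36 | (1R,3aR,8aR)-5-{2-[(3R,5aR,6R,7S,9aR)-3,7-dihydroxy-2,2,5a,7-tetramethyldecahydro-1-benzoxepin-6-yl]ethyl}-1-hydroxy-1,4,4,6-tetramethyl-2,3,3a,4,8,8a-hexahydroazulen-7(1H)-one (CNP0397160.1) | CC1=C(CC[C@@H]2[C@@]3(C)CC[C@@H](O)C(C)(C)O[C@@H]3CC[C@]2(C)O)C(C)(C)[C@@H]2CC[C@@](C)(O)[C@@H]2CC1=O | target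

**Summary**

Total step count: 23.
Longest linear sequence: 14 steps (steps 1 to 12, then 22 and 23, from 2-methylcyclopent-2-en-1-one); the AB-ring branch has 9 steps before the union.

Steps most likely to fail:

Step 6. The second sigmatropic shift must deliver the CH2 carbon to the ring face already carrying the new quaternary substituent. It may lag behind C-silylation or fragmentation of the acetate-derived ketene acetal, so the cascade could stall after one shift. The fallback sets out from diol 6 and comes back at keto ester 15. The secondary hydroxyl of 6 is silylated (TBSCl, imidazole) to give (1R,5S)-5-[(tert-butyldimethylsilyl)oxy]-1-methylcyclopent-2-en-1-ol F1, and the tertiary hydroxyl is acylated (isobutyric anhydride, DMAP) to give the isobutyrate F2. A single Ireland–Claisen rearrangement (LiN(i-Pr)2, TMSCl, THF, −78 → 23 °C) passes through the trimethylsilyl ketene acetal F3 and the trimethylsilyl ester F4 and should give, after aqueous work-up, the acid F5. Ethyllithium (2.2 equiv) converts the acid into the ethyl ketone F6 while no other carbonyl is present, and Bu4NF frees the allylic alcohol F7. A Johnson–Claisen rearrangement (trimethyl orthoacetate, propionic acid cat., xylene, 140 °C) through the mixed ketene acetal F8 then forms the CH2–ring bond thermally with the same suprafacial transfer and gives 15 directly, which also bypasses steps 7 and 8.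

Step 9. Closure of the seven-membered 1,3-dione may lose out to reversible aldol closure of the ester enolate onto the ketone (five-membered ring) or to intermolecular condensation. The fallback sets out from 15 and comes back at dione 16. The ketone alone is enolised and silylated (TBSOTf, Et3N) to give the silyl enol ether F9, and the ester is reduced to the aldehyde F10 (i-Bu2AlH, −78 °C), which fixes which carbon is nucleophile and which is electrophile. An intramolecular Mukaiyama aldol reaction (BF3·OEt2, CH2Cl2, −78 °C) should close ring C to the β-hydroxy ketone F11, and Dess–Martin oxidation gives 16.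

Step 22. Addition of the primary alkyllithium to the ketone flanked by a quaternary carbon and a tetrasubstituted alkene may be outrun by γ-deprotonation of the vinylogous ester or by silyl migration within the organolithium. The fallback sets out from 29 and comes back at 35, and uses a slimmer sp-hybridised nucleophile. Ozonolysis of the vinyl group (O3, then Me2S) gives the ring-B carbaldehyde F12, and the Ohira–Bestmann reagent (K2CO3, MeOH) gives the terminal alkyne F13. Deprotonation (n-BuLi) gives the lithium acetylide F14, which adds to 19 to give the propargylic carbinol F15; dilute HCl converts this into the enynone F16. Hydrogenation (H2, Pd/C, EtOAc) should saturate the alkyne while the tetrasubstituted enone alkene stays, which gives 35.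

Further compounds

F1 | step 6 | (1R,5S)-5-[(tert-butyldimethylsilyl)oxy]-1-methylcyclopent-2-en-1-ol | C[C@@]1(O)C=CC[C@@H]1O[Si](C)(C)C(C)(C)C
F2 | step 6 | (1R,5S)-5-[(tert-butyldimethylsilyl)oxy]-1-methylcyclopent-2-en-1-yl 2-methylpropanoate | C[C@@]1(OC(=O)C(C)C)C=CC[C@@H]1O[Si](C)(C)C(C)(C)C
F3 | step 6 | trimethylsilyl ketene acetal of F2 | C[C@@]1(OC(O[Si](C)(C)C)=C(C)C)C=CC[C@@H]1O[Si](C)(C)C(C)(C)C
F4 | step 6 | trimethylsilyl 2-[(1R,4S)-4-[(tert-butyldimethylsilyl)oxy]-3-methylcyclopent-2-en-1-yl]-2-methylpropanoate | CC1=C[C@H](C(C)(C)C(=O)O[Si](C)(C)C)C[C@@H]1O[Si](C)(C)C(C)(C)C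
F5 | step 6 | 2-[(1R,4S)-4-[(tert-butyldimethylsilyl)oxy]-3-methylcyclopent-2-en-1-yl]-2-methylpropanoic acid | CC1=C[C@H](C(C)(C)C(O)=O)C[C@@H]1O[Si](C)(C)C(C)(C)C
F6 | step 6 | 2-[(1R,4S)-4-[(tert-butyldimethylsilyl)oxy]-3-methylcyclopent-2-en-1-yl]-2-methylpentan-3-one | CC1=C[C@H](C(C)(C)C(=O)CC)C[C@@H]1O[Si](C)(C)C(C)(C)C
F7 | step 6 | 2-[(1R,4S)-4-hydroxy-3-methylcyclopent-2-en-1-yl]-2-methylpentan-3-one | CC1=C[C@H](C(C)(C)C(=O)CC)C[C@@H]1O
F8 | step 6 | mixed methyl ketene acetal of F7 | CC1=C[C@H](C(C)(C)C(=O)CC)C[C@@H]1OC(=C)OC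
F9 | step 9 | methyl 2-[(1R,5R)-5-{3-[(tert-butyldimethylsilyl)oxy]-2-methylpent-3-en-2-yl}-2-methylcyclopent-2-en-1-yl]acetate | CC1=CC[C@@H](C(C)(C)C(O[Si](C)(C)C(C)(C)C)=CC)[C@H]1CC(=O)OC
F10 | step 9 | 2-[(1R,5R)-5-{3-[(tert-butyldimethylsilyl)oxy]-2-methylpent-3-en-2-yl}-2-methylcyclopent-2-en-1-yl]acetaldehyde | CC1=CC[C@@H](C(C)(C)C(O[Si](C)(C)C(C)(C)C)=CC)[C@H]1CC=O
F11 | step 9 | (3aR,8aR)-7-hydroxy-1,4,4,6-tetramethyl-3a,4,6,7,8,8a-hexahydroazulen-5(3H)-one | CC1=CC[C@@H]2[C@H]1CC(O)C(C)C(=O)C2(C)C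
F12 | step 22 | ring-B carbaldehyde from ozonolysis of 29 | O=C[C@@H]1[C@@]2(C)CC[C@@H](O[Si](C)(C)C(C)(C)C)C(C)(C)O[C@@H]2CC[C@]1(C)O[Si](CC)(CC)CC
F13 | step 22 | ring-B ethynyl compound | C#C[C@@H]1[C@@]2(C)CC[C@@H](O[Si](C)(C)C(C)(C)C)C(C)(C)O[C@@H]2CC[C@]1(C)O[Si](CC)(CC)CC
F14 | step 22 | lithium acetylide of F13 | [Li]C#C[C@@H]1[C@@]2(C)CC[C@@H](O[Si](C)(C)C(C)(C)C)C(C)(C)O[C@@H]2CC[C@]1(C)O[Si](CC)(CC)CC
F15 | step 22 | propargylic carbinol from F14 and 19 | C[C@@]1(O[Si](CC)(CC)CC)CC[C@@H]2[C@H]1CC(OC)=C(C)C(O)(C#C[C@@H]1[C@@]3(C)CC[C@@H](O[Si](C)(C)C(C)(C)C)C(C)(C)O[C@@H]3CC[C@]1(C)O[Si](CC)(CC)CC)C2(C)C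
F16 | step 22 | enynone (alkyne analogue of 35) | C[C@@]1(O[Si](CC)(CC)CC)CC[C@@H]2[C@H]1CC(=O)C(C)=C(C#C[C@@H]1[C@@]3(C)CC[C@@H](O[Si](C)(C)C(C)(C)C)C(C)(C)O[C@@H]3CC[C@]1(C)O[Si](CC)(CC)CC)C2(C)C
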